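**Plan**

- Retrosynthetic cuts: the C9'=C10' bond of the diene (olefination), the C3–CH2CO2H bond (peroxycarbenium alkylation), then both C–O bonds of the peroxide by taking O2 out of C3/C5, which leaves a 1,2-dimethyl-2-alkylcyclopropan-1-ol. That is cut at its CH2 (cyclopropanation of a silyl enol ether), at the enone C=C (Wittig) and at C3'–C4' of the chain (sp3–sp3 coupling).
- Forward order: chain coupling, oxidation, Wittig, conjugate hydrosilylation, cyclopropanol, aerobic ring expansion of the three-membered carbocycle to the 1,2-dioxolan-3-ol, acetate, ester arm, then the diene and hydrolysis.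
- Enabling feature: ring atoms C3–C4–C5 are a three-carbon unit whose two ends are both fully substituted, each bears a methyl, and they are joined only through O1–O2. This is the skeleton of a cyclopropanol whose C1–C2 bond has been replaced by C–O–O–C. The C3 hydroxyl (ketone oxidation level) is the helper and is later exchanged for CH2CO2Me.
- Stereochemistry: C2' is bought with (S)-3-bromo-2-methylpropan-1-ol. C5 forms at a planar radical without control, so both epimers are expected. C3 is relayed from C5 by anti addition to the peroxycarbenium ion. The (3S,5R) isomer is isolated by separation after step 8. Diene geometry comes from an E-selective olefination.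

Key step: step 6

Remark: dioxolane locants are O1–O2–C3–C4–C5 with the acetic acid arm on C3; primed locants belong to the side chain on C5; all starting materials are taken as commercially available.

**Step 1**
Reactants: 1 (6-bromohexyloxy)(tert-butyl)dimethylsilane; 2 (S)-3-bromo-2-methylpropan-1-ol
Product: 5 (R)-9-[(tert-butyldimethylsilyl)oxy]-2-methylnonan-1-ol, via Grignard reagent 3 (not isolated), via magnesium alkoxide 4 (not isolated)
Conditions: 1, Mg, THF, 40 °C; 2, i-PrMgCl (1 equiv), THF, −20 °C; combine, Li2CuCl4 (3 mol %), −20 °C to rt; aq. NH4Cl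
Reagents that add atoms: none
Why: Copper-catalysed Kochi-type sp3–sp3 coupling of a primary alkyl Grignard reagent with a primary alkyl bromide whose hydroxyl is masked as the magnesium alkoxide; the stereocentre is one carbon away from the reacting CH2Br and is not touched, so (S) in 2 becomes (R) in 5 only through a change of CIP priorities.

**Step 2**
Reactants: 5 (R)-9-[(tert-butyldimethylsilyl)oxy]-2-methylnonan-1-ol
Product: 6 (R)-9-[(tert-butyldimethylsilyl)oxy]-2-methylnonanal
Conditions: Dess–Martin periodinane, NaHCO3, CH2Cl2, 0 °C to rt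
Reagents that add atoms: none
Why: Dess–Martin oxidation under buffered, non-basic conditions should give the α-branched aldehyde without epimerisation, and the aldehyde is used at once.

**Step 3**
Reactants: 6 (R)-9-[(tert-butyldimethylsilyl)oxy]-2-methylnonanal; 7 3-(triphenyl-λ5-phosphanylidene)butan-2-one
Product: 8 (3E,5R)-12-[(tert-butyldimethylsilyl)oxy]-3,5-dimethyldodec-3-en-2-one
Conditions: PhMe, 90 °C
Reagents that add atoms: none
Why: Wittig olefination with a ketone-stabilised ylide under neutral conditions should give the (E)-trisubstituted enone (its geometry has no consequence later) without touching the now allylic stereocentre.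

**Step 4**
Reactants: 8 (3E,5R)-12-[(tert-butyldimethylsilyl)oxy]-3,5-dimethyldodec-3-en-2-one
Product: 9 (5R)-12-[(tert-butyldimethylsilyl)oxy]-2-{[dimethyl(phenyl)silyl]oxy}-3,5-dimethyldodec-2-ene (E/Z mixture)
Conditions: [(Ph3P)CuH]6 (3 mol %), PhMe2SiH (1.5 equiv), PhMe, rt
Reagents that add atoms: dimethylphenylsilane, C[SiH](C)c1ccccc1
Why: Copper hydride-catalysed conjugate reduction (1,4-hydrosilylation) puts hydride on C4 and silicon on the enolate oxygen, so the tetrasubstituted silyl enol ether forms regiospecifically on the side of the future quaternary carbon, which enolisation of the saturated ketone would not guarantee; no stereocentre is formed.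

**Step 5**
Reactants: 9 (5R)-12-[(tert-butyldimethylsilyl)oxy]-2-{[dimethyl(phenyl)silyl]oxy}-3,5-dimethyldodec-2-ene
Product: 11 2-{(2R)-9-[(tert-butyldimethylsilyl)oxy]-2-methylnonyl}-1,2-dimethylcyclopropan-1-ol (mixture of ring diastereomers), via siloxycyclopropane 10 (not isolated)
Conditions: Et2Zn, CH2I2, CH2Cl2, 0 °C to rt; then K2CO3, MeOH, 0 °C
Reagents that add atoms: diiodomethane, ICI
Why: Furukawa-modified Simmons–Smith cyclopropanation of the electron-rich silyl enol ether (the only alkene) adds CH2 across C2=C3, and mild methanolysis of the labile aryldimethylsilyl ether frees the tertiary cyclopropanol while the primary TBS ether stays; the two ring stereocentres form as a mixture, which is harmless because both are erased in step 6.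

**Step 6**
Reactants: 11 2-{(2R)-9-[(tert-butyldimethylsilyl)oxy]-2-methylnonyl}-1,2-dimethylcyclopropan-1-ol
Product: 13 5-{(2R)-9-[(tert-butyldimethylsilyl)oxy]-2-methylnonyl}-3,5-dimethyl-1,2-dioxolan-3-ol (mixture at C3 and C5), via hydroperoxy ketone 12 (not isolated)
Conditions: Mn(acac)3 (2 mol %), O2 (1 atm), PhH, rt
Reagents that add atoms: dioxygen, O=O
Why: Trivalent manganese exchanges onto the cyclopropanol oxygen and oxidises it to the cyclopropyloxy radical, which opens by β-scission of the C1–C2 bond to the tertiary β-keto alkyl radical; this captures O2, and the peroxyl radical is reduced by divalent manganese and protonated to hydroperoxy ketone 12 while the trivalent catalyst returns. The closest known reaction type is the manganese-catalysed aerobic ring expansion of cyclopropanols to 1,2-dioxolan-3-ols. The three-membered carbocycle thus takes up the O–O unit between C1 and C2, and the five-membered ring closes by 5-exo-trig addition of the hydroperoxide O–H to the ketone. Of the two new stereocentres, C5 is formed at a planar tertiary radical with no controlling element, so both epimers are expected, and C3 is an equilibrating hemiketal that is erased in step 8. The step needs regioselective scission toward the quaternary carbon (C1–C2 rather than C1–C3), which the stability of a tertiary over a primary radical secures, and trapping by O2 ahead of hydrogen abstraction, which the O2-saturated medium secures.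

**Step 7**
Reactants: 13 5-{(2R)-9-[(tert-butyldimethylsilyl)oxy]-2-methylnonyl}-3,5-dimethyl-1,2-dioxolan-3-ol
Product: 14 5-{(2R)-9-[(tert-butyldimethylsilyl)oxy]-2-methylnonyl}-3,5-dimethyl-1,2-dioxolan-3-yl acetate (mixture at C3 and C5)
Conditions: Ac2O, pyridine, DMAP (cat.), CH2Cl2, 0 °C
Reagents that add atoms: acetic anhydride, CC(=O)OC(C)=O
Why: DMAP-catalysed acylation turns the peroxy hemiketal hydroxyl into a leaving group for ionisation; the C3 configuration is irrelevant because step 8 passes through a planar cation.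

**Step 8**
Reactants: 14 5-{(2R)-9-[(tert-butyldimethylsilyl)oxy]-2-methylnonyl}-3,5-dimethyl-1,2-dioxolan-3-yl acetate; 15 tert-butyl[(1-methoxyethenyl)oxy]dimethylsilane
Product: 16 methyl 2-[(3S,5R)-5-{(2R)-9-[(tert-butyldimethylsilyl)oxy]-2-methylnonyl}-3,5-dimethyl-1,2-dioxolan-3-yl]acetate
Conditions: TiCl4 (1.1 equiv), CH2Cl2, −78 °C; then preparative HPLC
Reagents that add atoms: none
Why: TiCl4 ionises the acetate to a cyclic peroxycarbenium ion at C3, which the silyl ketene acetal captures in a Mukaiyama-type addition, a known way to 3,3,5,5-tetrasubstituted 1,2-dioxolane-3-acetates; attack anti to the larger C5 substituent (the branched chain, not methyl) should place CH2CO2Me trans to the chain, that is (3S) in the (5R) series, and 16 is then separated from its (3R,5S) diastereomer (mirror-image ring, same chain centre) and from the minor cis isomers.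

**Step 9**
Reactants: 16 methyl 2-[(3S,5R)-5-{(2R)-9-[(tert-butyldimethylsilyl)oxy]-2-methylnonyl}-3,5-dimethyl-1,2-dioxolan-3-yl]acetate
Product: 17 methyl 2-[(3S,5R)-5-[(2R)-9-hydroxy-2-methylnonyl]-3,5-dimethyl-1,2-dioxolan-3-yl]acetate
Conditions: HF·pyridine, pyridine, THF, 0 °C to rt
Reagents that add atoms: none
Why: Fluoride desilylation under buffered, mildly acidic conditions removes the primary TBS ether without base, so the β-peroxy ester cannot open by E1cB elimination.

**Step 10**
Reactants: 17 methyl 2-[(3S,5R)-5-[(2R)-9-hydroxy-2-methylnonyl]-3,5-dimethyl-1,2-dioxolan-3-yl]acetate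
Product: 18 methyl 2-[(3S,5R)-3,5-dimethyl-5-[(2R)-2-methyl-9-oxononyl]-1,2-dioxolan-3-yl]acetate
Conditions: Dess–Martin periodinane, NaHCO3, CH2Cl2, 0 °C to rt
Reagents that add atoms: none
Why: Dess–Martin oxidation is neutral and should leave the dialkyl peroxide and the ester untouched.

**Step 11**
Reactants: 18 methyl 2-[(3S,5R)-3,5-dimethyl-5-[(2R)-2-methyl-9-oxononyl]-1,2-dioxolan-3-yl]acetate; 19 diethyl [(2E)-3-phenylprop-2-en-1-yl]phosphonate
Product: 21 methyl 2-[(3S,5R)-3,5-dimethyl-5-[(2R,9E,11E)-2-methyl-12-phenyldodeca-9,11-dien-1-yl]-1,2-dioxolan-3-yl]acetate, via lithiated phosphonate 20 (not isolated)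
Conditions: 19, LiHMDS (1.0 equiv), THF, −78 °C; then 18, −78 °C to rt; aq. NH4Cl
Reagents that add atoms: none
Why: Horner–Wadsworth–Emmons olefination with the stabilised allylic phosphonate anion should form the new C9'=C10' bond with E geometry while the E styrenyl bond of the reagent is retained; the pre-formed anion should add to the aldehyde at low temperature faster than it deprotonates the ester.

**Step 12**
Reactants: 21 methyl 2-[(3S,5R)-3,5-dimethyl-5-[(2R,9E,11E)-2-methyl-12-phenyldodeca-9,11-dien-1-yl]-1,2-dioxolan-3-yl]acetate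
Product: 22 2-[(3S,5R)-3,5-dimethyl-5-[(2R,9E,11E)-2-methyl-12-phenyldodeca-9,11-dien-1-yl]-1,2-dioxolan-3-yl]acetic acid
Conditions: LiOH, THF/H2O, 0 °C to rt; then 1 M HCl to pH 3
Reagents that add atoms: lithium hydroxide, [Li+].[OH-]
Why: Saponification of the methyl ester at 0 °C, a standard reaction for esters of 3,3,5,5-tetrasubstituted 1,2-dioxolane-3-acetic acids, should leave the diene and the peroxide intact, since neither peroxide carbon carries a hydrogen and the Kornblum–DeLaMare pathway is closed.

**Compound list**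

1 | (6-bromohexyloxy)(tert-butyl)dimethylsilane | BrCCCCCCO[Si](C)(C)C(C)(C)C | starting material
2 | (S)-3-bromo-2-methylpropan-1-ol | C[C@H](CBr)CO | starting material
3 | {6-[(tert-butyldimethylsilyl)oxy]hexyl}magnesium bromide | Br[Mg]CCCCCCO[Si](C)(C)C(C)(C)C | intermediate
4 | chloromagnesium (S)-3-bromo-2-methylpropan-1-olate | C[C@H](CBr)CO[Mg]Cl | intermediate
5 | (R)-9-[(tert-butyldimethylsilyl)oxy]-2-methylnonan-1-ol | C[C@H](CCCCCCCO[Si](C)(C)C(C)(C)C)CO | intermediate
6 | (R)-9-[(tert-butyldimethylsilyl)oxy]-2-methylnonanal | C[C@H](CCCCCCCO[Si](C)(C)C(C)(C)C)C=O | intermediate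
7 | 3-(triphenyl-λ5-phosphanylidene)butan-2-one | CC(=O)C(C)=P(c1ccccc1)(c1ccccc1)c1ccccc1 | starting material
8 | (3E,5R)-12-[(tert-butyldimethylsilyl)oxy]-3,5-dimethyldodec-3-en-2-one | C[C@H](CCCCCCCO[Si](C)(C)C(C)(C)C)/C=C(\C)C(C)=O | intermediate
9 | (5R)-12-[(tert-butyldimethylsilyl)oxy]-2-{[dimethyl(phenyl)silyl]oxy}-3,5-dimethyldodec-2-ene, E/Z mixture | C[C@H](CCCCCCCO[Si](C)(C)C(C)(C)C)CC(C)=C(C)O[Si](C)(C)c1ccccc1 | intermediate
10 | tert-butyl{[(8R)-9-(2-{[dimethyl(phenyl)silyl]oxy}-1,2-dimethylcyclopropyl)-8-methylnonyl]oxy}dimethylsilane, ring diastereomers | C[C@H](CCCCCCCO[Si](C)(C)C(C)(C)C)CC1(C)CC1(C)O[Si](C)(C)c1ccccc1 | intermediate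
11 | 2-{(2R)-9-[(tert-butyldimethylsilyl)oxy]-2-methylnonyl}-1,2-dimethylcyclopropan-1-ol, ring diastereomers | C[C@H](CCCCCCCO[Si](C)(C)C(C)(C)C)CC1(C)CC1(C)O | intermediate
12 | (6R)-13-[(tert-butyldimethylsilyl)oxy]-4-hydroperoxy-4,6-dimethyltridecan-2-one, both C4 epimers | C[C@H](CCCCCCCO[Si](C)(C)C(C)(C)C)CC(C)(OO)CC(C)=O | intermediate
13 | 5-{(2R)-9-[(tert-butyldimethylsilyl)oxy]-2-methylnonyl}-3,5-dimethyl-1,2-dioxolan-3-ol, mixture at C3 and C5 | C[C@H](CCCCCCCO[Si](C)(C)C(C)(C)C)CC1(C)CC(C)(O)OO1 | intermediate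
14 | 5-{(2R)-9-[(tert-butyldimethylsilyl)oxy]-2-methylnonyl}-3,5-dimethyl-1,2-dioxolan-3-yl acetate, mixture at C3 and C5 | C[C@H](CCCCCCCO[Si](C)(C)C(C)(C)C)CC1(C)CC(C)(OC(C)=O)OO1 | intermediate
15 | tert-butyl[(1-methoxyethenyl)oxy]dimethylsilane | COC(=C)O[Si](C)(C)C(C)(C)C | starting material
16 | methyl 2-[(3S,5R)-5-{(2R)-9-[(tert-butyldimethylsilyl)oxy]-2-methylnonyl}-3,5-dimethyl-1,2-dioxolan-3-yl]acetate | C[C@H](CCCCCCCO[Si](C)(C)C(C)(C)C)C[C@]1(C)C[C@@](C)(CC(=O)OC)OO1 | intermediate
17 | methyl 2-[(3S,5R)-5-[(2R)-9-hydroxy-2-methylnonyl]-3,5-dimethyl-1,2-dioxolan-3-yl]acetate | C[C@H](CCCCCCCO)C[C@]1(C)C[C@@](C)(CC(=O)OC)OO1 | intermediate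
18 | methyl 2-[(3S,5R)-3,5-dimethyl-5-[(2R)-2-methyl-9-oxononyl]-1,2-dioxolan-3-yl]acetate | C[C@H](CCCCCCC=O)C[C@]1(C)C[C@@](C)(CC(=O)OC)OO1 | intermediate
19 | diethyl [(2E)-3-phenylprop-2-en-1-yl]phosphonate | CCOP(=O)(C/C=C/c1ccccc1)OCC | starting material
20 | lithium salt of the α-carbanion of diethyl [(2E)-3-phenylprop-2-en-1-yl]phosphonate | [Li+].CCOP(=O)([CH-]/C=C/c1ccccc1)OCC | intermediate
21 | methyl 2-[(3S,5R)-3,5-dimethyl-5-[(2R,9E,11E)-2-methyl-12-phenyldodeca-9,11-dien-1-yl]-1,2-dioxolan-3-yl]acetate | C[C@H](CCCCCC/C=C/C=C/c1ccccc1)C[C@]1(C)C[C@@](C)(CC(=O)OC)OO1 | intermediate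
22 | 2-[(3S,5R)-3,5-dimethyl-5-[(2R,9E,11E)-2-methyl-12-phenyldodeca-9,11-dien-1-yl]-1,2-dioxolan-3-yl]acetic acid | C[C@H](CCCCCC/C=C/C=C/c1ccccc1)C[C@]1(C)C[C@@](C)(CC(=O)O)OO1 | target

**Step count and risks**

Total step count: 12. Longest linear sequence: 12 steps (from 1 and 2 to 22).

Steps most likely to fail:

1. Step 8. The Lewis acid that ionises the acetate may also trigger heterolysis of the O–O bond (Hock-type fragmentation), and facial discrimination between methyl and the chain CH2 on C5 may be weak, so more of the cis isomers would form. The fallback sets out from 14 and comes back at 16. It swaps the ester enolate equivalent for a softer π-nucleophile and Lewis acid and builds the carboxyl group by oxidation afterwards. SnCl4-mediated allylation of 14 with allyltrimethylsilane (CH2Cl2, −78 °C) should give tert-butyl({(8R)-9-[(3R,5R)-3,5-dimethyl-3-(prop-2-en-1-yl)-1,2-dioxolan-5-yl]-8-methylnonyl}oxy)dimethylsilane F3, on which the isomer separation is done. Ozonolysis (O3, CH2Cl2, −78 °C; Me2S) should give 2-[(3S,5R)-5-{(2R)-9-[(tert-butyldimethylsilyl)oxy]-2-methylnonyl}-3,5-dimethyl-1,2-dioxolan-3-yl]acetaldehyde F4. Pinnick oxidation (NaClO2, NaH2PO4, 2-methylbut-2-ene) should give 2-[(3S,5R)-5-{(2R)-9-[(tert-butyldimethylsilyl)oxy]-2-methylnonyl}-3,5-dimethyl-1,2-dioxolan-3-yl]acetic acid F5, and TMSCHN2 in MeOH/PhMe returns 16.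

2. Step 6. The radical chain may stall, or the peroxy hemiketal may be degraded further by the manganese catalyst (alkoxy-radical β-scission, epoxy ketone formation). In addition, capture of dioxygen by the open radical cannot be made face-selective, which puts the whole burden of the C5 configuration on the later separation. The fallback sets out from 5 and comes back at 16, building the dioxolane and the ester arm together by a peroxycarbenium–alkene annulation. Appel iodination of 5 (I2, PPh3, imidazole) should give tert-butyl{[(8R)-9-iodo-8-methylnonyl]oxy}dimethylsilane F1. Copper-catalysed coupling with isopropenylmagnesium bromide (Li2CuCl4, THF) should give tert-butyl{[(8R)-8,10-dimethylundec-10-en-1-yl]oxy}dimethylsilane F2. Formal (3+2) annulation of F2 with the peroxycarbenium ion generated by SnCl4 (CH2Cl2, −78 °C) from methyl 3-methoxy-3-[(triethylsilyl)peroxy]butanoate should then give 16 after the same isomer separation.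

3. Step 11. The phosphonate anion may deprotonate the carbon α to the ester, after which E1cB loss of the peroxide oxygen opens the ring; the E selectivity at the new double bond may also be incomplete. The fallback sets out from 18 and comes back at 21, forming each diene bond with defined geometry by cross-coupling. Seyferth–Gilbert homologation with the Ohira–Bestmann reagent (K2CO3, MeOH, 0 °C) should give methyl 2-[(3S,5R)-3,5-dimethyl-5-[(2R)-2-methyldec-9-yn-1-yl]-1,2-dioxolan-3-yl]acetate F6. Hydroboration with pinacolborane catalysed by Cp2Zr(H)Cl should give methyl 2-[(3S,5R)-3,5-dimethyl-5-[(2R,9E)-2-methyl-10-(4,4,5,5-tetramethyl-1,3,2-dioxaborolan-2-yl)dec-9-en-1-yl]-1,2-dioxolan-3-yl]acetate F7. Suzuki–Miyaura coupling with (E)-(2-bromoethenyl)benzene (Pd(PPh3)4, aq. K3PO4, THF) should give 21.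

**Further compounds**

F1 | step 6 | tert-butyl{[(8R)-9-iodo-8-methylnonyl]oxy}dimethylsilane | C[C@H](CCCCCCCO[Si](C)(C)C(C)(C)C)CI
F2 | step 6 | tert-butyl{[(8R)-8,10-dimethylundec-10-en-1-yl]oxy}dimethylsilane | C[C@H](CCCCCCCO[Si](C)(C)C(C)(C)C)CC(C)=C
F3 | step 8 | tert-butyl({(8R)-9-[(3R,5R)-3,5-dimethyl-3-(prop-2-en-1-yl)-1,2-dioxolan-5-yl]-8-methylnonyl}oxy)dimethylsilane | C[C@H](CCCCCCCO[Si](C)(C)C(C)(C)C)C[C@]1(C)C[C@@](C)(CC=C)OO1
F4 | step 8 | 2-[(3S,5R)-5-{(2R)-9-[(tert-butyldimethylsilyl)oxy]-2-methylnonyl}-3,5-dimethyl-1,2-dioxolan-3-yl]acetaldehyde | C[C@H](CCCCCCCO[Si](C)(C)C(C)(C)C)C[C@]1(C)C[C@@](C)(CC=O)OO1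
F5 | step 8 | 2-[(3S,5R)-5-{(2R)-9-[(tert-butyldimethylsilyl)oxy]-2-methylnonyl}-3,5-dimethyl-1,2-dioxolan-3-yl]acetic acid | C[C@H](CCCCCCCO[Si](C)(C)C(C)(C)C)C[C@]1(C)C[C@@](C)(CC(=O)O)OO1
F6 | step 11 | methyl 2-[(3S,5R)-3,5-dimethyl-5-[(2R)-2-methyldec-9-yn-1-yl]-1,2-dioxolan-3-yl]acetate | C[C@H](CCCCCCC#C)C[C@]1(C)C[C@@](C)(CC(=O)OC)OO1
F7 | step 11 | methyl 2-[(3S,5R)-3,5-dimethyl-5-[(2R,9E)-2-methyl-10-(4,4,5,5-tetramethyl-1,3,2-dioxaborolan-2-yl)dec-9-en-1-yl]-1,2-dioxolan-3-yl]acetate | C[C@H](CCCCCC/C=C/B1OC(C)(C)C(C)(C)O1)C[C@]1(C)C[C@@](C)(CC(=O)OC)OO1
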